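The numbers in the tables are simulated with constants of no real substance, and the scatter is random.

A feed over 20 h is slow or fast according to how long D lasts, so that time comes first.

| flask | L | Z | D | remark | time |
|---|---|---|---|---|---|
| north-west | 0.10 M | 0.60 equiv | 10 mol% | run made earlier |  |
| east | 0.10 M | 0.60 equiv | 6.7 mol% | run made earlier |  |
| south-west | 0.10 M | 0.60 equiv | 15 mol% | run made earlier |  |
| west | 0.050 M | 0.60 equiv | 10 mol% | run made earlier |  |
| epsilon | 0.10 M | 0.600 equiv | 10 mol% | everything together at the start | 30 h |
| zeta | 0.10 M | 0.600 equiv (fed, over 20 h) | 10 mol% | all else is in the flask from the start; the feed brings no volume worth counting | 30 h |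
| eta | 0.10 M (fed, over 20 h) | 0.600 equiv | 10 mol% | all else is in the flask from the start; the feed brings no volume worth counting | 30 h |

| run | time / h | J / % |
|---|---|---|
| north-west | 4.00 | 18 |
| north-west | 10.0 | 26 |
| north-west | 20.0 | 24 |
| north-west | 30.0 | 22 |
| east | 8.00 | 15 |
| east | 15.0 | 18 |
| east | 25.0 | 11 |
| east | 30.0 | 13 |
| south-west | 2.50 | 22 |
| south-west | 6.00 | 33 |
| south-west | 12.0 | 32 |
| south-west | 30.0 | 31 |
| west | 8.00 | 19 |
| west | 15.0 | 15 |
| west | 25.0 | 21 |
| west | 30.0 | 17 |

(each reading ± 2 percentage points)



- the flask that comes out highest in amount of J, in percent of the L charged, or "all alike" when all lie within 1.5 percentage points (epsilon / zeta / eta / all alike)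
- J at the end, in percent of the L charged, epsilon
- J at the end, in percent of the L charged, zeta
- J at the end, in percent of the L charged, eta

In the north-west run J levels off at about 24.0%, the mean of the last three readings, or 2.40 J per D (the turnover number). Now work with what is left. At 4.00 h the part of that plateau still to come is 25.0%. If this part falls exponentially, the life of D, the time in which it shrinks by the factor e, is 2.89 h. This is a reading, and a loose one at a scatter of 2 percentage points.

Two views fit these runs, which all hold Z at 0.60 equiv. The forecast says Z kills D: “Feeding Z then keeps Z low and greatly raises turnovers”. It gives epsilon 23%, zeta 42% (range 20% to 57%), eta 8% (range 2% to 25%), and names zeta as highest.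

I hold that L kills D, so D's clock runs in zeta whatever the feed does. Turnover then grows with the Z fed so far while D decays over its life, and the integral gives the plateau times life over feed time. That share is 0.144, so my zeta is 3.46%, far less than the forecast's. In eta, with L kept low, I expect at least the plateau.

    L + D ⇌ G (K = 4.20 M⁻¹, k = 69.0 M⁻¹ h⁻¹)
    Z + G → E (k = 110 M⁻¹ h⁻¹)
    E ⇌ D + J (K = 1.20 M, k = 280 h⁻¹)
    L + G → X (k = 11.0 M⁻¹ h⁻¹)
    Z + J → Q (k = 2.10 M⁻¹ h⁻¹)

Eta gives 25.4%, epsilon 21.7%, zeta 3.02%, so eta is highest. The forecast's view keeps the ground where L and Z stand in the earlier ratio: its epsilon of 23% lies close to the result. At the end of the feed, 20.0 h, zeta held 72.9% of its Z unused and 97.5% of its catalyst as X. With G, E and D as the fraction left, 2.51%, the life in zeta comes to 5.43 h, longer than the 2.89 h read earlier.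

In a neighbour flask, zeta at 0.040 M of L, the scheme's loss of D passes through L twice, so I scale zeta's life of 5.43 h by the square of L to 33.9 h, and by that estimate 41.3% of the catalyst stays outside X up to 30 h. The computed neighbour flask holds 30.2% of its catalyst as G, E and D at 30.0 h, and gives 12.3% of J, beside 6.45% of Q.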